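**Retrosynthetic overview**
- Feature: ring A carries the chain at C1, the ether O at C3 and OH at C5. Ring B carries the ether O at C1, OH at C2 and C4, and the chain at C6. The C5–OH of ring A and the C4–OH of ring B each sit on the only carbon of their ring that lies between two unsubstituted CH positions.
- The last operations add oxygen only. The ring B C2 methyl ether is cleaved at the very end. Before that, both exposed C–H bonds of the oxygen-poor macrocycle become C–OH by double iridium C–H borylation and peroxide oxidation.
- The methoxy macrocycle comes from a macrocyclic ene-diol by alkene saturation and hydrogenolysis of two benzylic C–OH bonds. The ene-diol comes from ring-closing metathesis at C7=C8 of the C14 tether.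
- The metathesis substrate comes from a diaryl ether dialdehyde and two hept-6-enyl Grignard units. The dialdehyde comes from SNAr at a C–F bond ortho to CHO.
- Ring order: rings A and B are bought, and the 20-membered macrocycle (step 3) is the only ring made. The target has no stereocentre.

Key step: step 5

Remark: the carbinol configuration in 6 and 7 and the alkene geometry in 7 are left uncontrolled, because step 4 erases both.

**Step 1**
Reactants: 1 2-fluoro-3-methoxybenzaldehyde; 2 3-hydroxybenzaldehyde
Product: 3 2-(3-formylphenoxy)-3-methoxybenzaldehyde
Conditions: K2CO3, DMAc, 120 °C, N2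
Reagents that add atoms: none
Why: Nucleophilic aromatic substitution (SNAr), in which the ortho formyl group of 1 stabilises the Meisenheimer adduct and fluoride leaves readily, so the doubly flanked C–O bond forms without the copper-mediated arylation of a chelating, di-ortho-substituted salicylaldehyde-type phenol.

**Step 2**
Reactants: 3 2-(3-formylphenoxy)-3-methoxybenzaldehyde; 4 7-bromohept-1-ene (2.6 equiv)
Product: 6 1-[2-[3-(1-hydroxyoct-7-enyl)phenoxy]-3-methoxyphenyl]oct-7-en-1-ol (bis-carbinol; diastereomer mixture), via hept-6-enylmagnesium bromide 5 (not isolated)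
Conditions: Mg, THF, 40 °C; then 3, THF, 0 °C to rt; sat. aq NH4Cl
Reagents that add atoms: magnesium, [Mg] (held only in intermediate 5)
Why: Grignard addition, in which both non-enolisable aryl aldehydes accept the primary alkylmagnesium reagent, the terminal alkenes stay inert, and the two carbinol centres form without control, which is harmless because step 4 removes them.

**Step 3**
Reactants: 6 bis-carbinol diene
Product: 7 macrocyclic ene-diol (20-membered ring; ring A C1–CH(OH)(CH2)5CH=CH(CH2)5CH(OH)–ring B C6; ring A C3–O–ring B C1; OMe on ring B C2; E/Z and diastereomer mixture)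
Conditions: second-generation Grubbs catalyst RuCl2(=CHPh)(PCy3)(H2IMes) (5 mol%), 1,4-benzoquinone (10 mol%), CH2Cl2 (1 mM), reflux
Reagents that add atoms: none
Why: Ring-closing metathesis of two unhindered terminal alkenes at high dilution is driven by loss of ethene, neither arm holds a second alkene that could be clipped off as a small cycloalkene, and benzoquinone suppresses alkene migration.

**Step 4**
Reactants: 7 macrocyclic ene-diol
Product: 8 methoxy cyclophane (ring A C1–(CH2)14–ring B C6; ring A C3–O–ring B C1; OMe on ring B C2; no other oxygen)
Conditions: H2 (4 atm), Pd/C, AcOH, cat. H2SO4, 40 °C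
Reagents that add atoms: none
Why: Catalytic hydrogenation of the alkene runs together with acid-assisted hydrogenolysis of the two secondary benzylic C–O bonds over Pd/C, conditions that leave the diaryl ether, the aryl methyl ether and the arenes untouched.

**Step 5**
Reactants: 8 methoxy cyclophane
Product: 10 macrocyclic diol mono-methyl ether (OH on ring A C5 and on ring B C4; OMe on ring B C2), via macrocyclic bis(pinacol boronate) 9 (not isolated)
Conditions: [Ir(OMe)(cod)]2 (3 mol%), 4,4'-di-tert-butyl-2,2'-bipyridine (dtbpy, 6 mol%), B2pin2 (3 equiv), THF, 80 °C, sealed; then aq NaOH, 30% H2O2, 0 °C to rt, same flask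
Reagents that add atoms: bis(pinacolato)diboron, CC1(C)OB(OC1(C)C)B1OC(C)(C)C(C)(C)O1 (its Bpin groups stay only in intermediate 9); hydrogen peroxide, OO (the two new oxygen atoms)
Why: This is iridium-catalysed aromatic C–H borylation followed by oxidation of the aryl boronates, the known one-pot route from arenes to phenols. [Ir(OMe)(cod)]2 (monovalent iridium), dtbpy and B2pin2 give (dtbpy)Ir(Bpin)3 (trivalent iridium), which cleaves an aryl C–H bond, releases Ar–Bpin and is reloaded by B2pin2; hydroperoxide then adds to boron and the aryl group shifts from B to O, so each oxygen ends on the carbon that was borylated. The step needs site selectivity on two rings at once, and crowding alone secures it: on ring A, C2–H lies between chain and ether oxygen while C4–H and C6–H each have one ortho neighbour, which leaves C5–H; on ring B, C3–H sits beside OMe and C5–H beside the chain, which leaves C4–H. Both open C–H bonds point away from the 20-membered ring, so the tether does not shield them, and once each ring carries its Bpin group no unhindered C–H remains, so excess B2pin2 can push the slow, electron-rich rings to full conversion without over-borylation. The closest known cases are the conversion of 1,3-disubstituted arenes into 3,5-disubstituted phenols and the C5 functionalisation of 1,2,3-trisubstituted arenes. Two C–O bonds form, no ring is closed and no stereocentre arises.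

**Step 6**
Reactants: 10 macrocyclic diol mono-methyl ether
Product: 11 target triol CNP0173380.0
Conditions: BBr3 (5 equiv), CH2Cl2, −78 °C to rt; then degassed H2O, argon
Reagents that add atoms: none
Why: In this Lewis acid ether cleavage BBr3 binds the methoxy oxygen and bromide attacks the methyl carbon (SN2), the diaryl ether offers no sp3 carbon and survives, and the extra equivalents cover the two free phenols.

**Compound list**
1 | 2-fluoro-3-methoxybenzaldehyde | COc1cccc(C=O)c1F | starting material
2 | 3-hydroxybenzaldehyde | O=Cc1cccc(O)c1 | starting material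
3 | 2-(3-formylphenoxy)-3-methoxybenzaldehyde | COc1cccc(C=O)c1Oc1cccc(C=O)c1 | intermediate
4 | 7-bromohept-1-ene | C=CCCCCCBr | starting material
5 | hept-6-enylmagnesium bromide (made and used in THF) | C=CCCCCC[Mg]Br | intermediate
6 | 1-[2-[3-(1-hydroxyoct-7-enyl)phenoxy]-3-methoxyphenyl]oct-7-en-1-ol (diastereomer mixture) | COc1cccc(C(O)CCCCCC=C)c1Oc1cccc(C(O)CCCCCC=C)c1 | intermediate
7 | macrocyclic ene-diol, C7=C8 alkene and C1/C14 carbinols in the tether (E/Z and diastereomer mixture) | COc1cccc2C(O)CCCCCC=CCCCCCC(O)c3cccc(c3)Oc12 | intermediate
8 | methoxy cyclophane, saturated (CH2)14 tether, OMe on ring B C2 | COc1cccc2CCCCCCCCCCCCCCc3cccc(c3)Oc12 | intermediate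
9 | macrocyclic bis(pinacol boronate), Bpin on ring A C5 and ring B C4 | COc1cc(B3OC(C)(C)C(C)(C)O3)cc2CCCCCCCCCCCCCCc4cc(B5OC(C)(C)C(C)(C)O5)cc(c4)Oc12 | intermediate
10 | macrocyclic diol, ring B C2 mono-methyl ether | COc1cc(O)cc2CCCCCCCCCCCCCCc3cc(O)cc(c3)Oc12 | intermediate
11 | CNP0173380.0 | Oc1cc2cc(c1)Oc1c(O)cc(O)cc1CCCCCCCCCCCCCC2 | target

Total step count: 6. Longest linear sequence: 6 (steps 1 to 6).

**Steps most likely to fail**

1. **Step 5.**
   - What may go wrong: the second borylation may stall on the electron-rich rings. Some borylation may leak to ring B C3–H beside the small methoxy group. Alkaline peroxide may over-oxidise the newly formed para-aryloxyphenol.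
   - Fallback (sets out from 5, comes back at 11): the two oxygens are bought in as methyl ethers, so no late C–H oxidation is needed. 2-bromo-3,5-dimethoxybenzaldehyde F1 and 3-hydroxy-5-methoxybenzaldehyde F2 are joined by Ullmann-type coupling (CuI, monovalent copper, N,N-dimethylglycine, Cs2CO3, 1,4-dioxane, 100 °C) to give 2-(3-formyl-5-methoxyphenoxy)-3,5-dimethoxybenzaldehyde F3. Grignard reagent 5 adds to both aldehydes to give the trimethoxy bis-carbinol F4. Ring-closing metathesis under the conditions of step 3 gives the trimethoxy macrocyclic ene-diol F5. Hydrogenation with hydrogenolysis as in step 4 gives the tri-O-methyl ether of the target F6. BBr3 in CH2Cl2 then cleaves all three methyl ethers to 11.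

2. **Step 3.**
   - What may go wrong: intermolecular metathesis to oligomers competes with closure of a conformationally unbiased 20-membered ring. Alkene migration before closure would cause ring contraction by one carbon.
   - Fallback (sets out from 3, comes back at 8, replacing steps 2 to 4): the ring is closed by two Wittig olefinations at the benzylic carbons. 1,12-dibromododecane F7 and PPh3 (MeCN, reflux) give dodecane-1,12-diylbis(triphenylphosphonium) dibromide F8. NaHMDS (2 equiv, THF, 0 °C) converts it into the C12 bis-ylide F9. This and dialdehyde 3 are fed slowly and at equal rates into a large volume of THF, so that the second olefination is intramolecular, which should give the macrocyclic 1,13-diene F10. H2, Pd/C, EtOAc then gives 8.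

3. **Step 4.**
   - What may go wrong: after the alkene is saturated, C–O hydrogenolysis may stall at the ring A carbinol, which has no ortho or para donor to help ionisation.
   - Fallback (sets out from 7, comes back at 8): the C–O bonds are removed by elimination instead of hydrogenolysis. Catalytic p-TsOH in toluene at reflux with a water separator dehydrates both carbinols to the macrocyclic triene F11. Neutral hydrogenation (H2, Pd/C, EtOAc) of all three alkenes gives 8.

**Further compounds**
F1 | step 5 | 2-bromo-3,5-dimethoxybenzaldehyde (bought) | COc1cc(OC)c(Br)c(C=O)c1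
F2 | step 5 | 3-hydroxy-5-methoxybenzaldehyde (bought) | COc1cc(O)cc(C=O)c1
F3 | step 5 | 2-(3-formyl-5-methoxyphenoxy)-3,5-dimethoxybenzaldehyde | COc1cc(OC)c(Oc2cc(OC)cc(C=O)c2)c(C=O)c1
F4 | step 5 | trimethoxy bis-carbinol (diastereomer mixture) | COc1cc(OC)c(Oc2cc(OC)cc(C(O)CCCCCC=C)c2)c(C(O)CCCCCC=C)c1
F5 | step 5 | trimethoxy macrocyclic ene-diol (E/Z and diastereomer mixture) | COc1cc(OC)c2Oc3cc(OC)cc(c3)C(O)CCCCCC=CCCCCCC(O)c2c1
F6 | step 5 | tri-O-methyl ether of the target | COc1cc(OC)c2Oc3cc(OC)cc(c3)CCCCCCCCCCCCCCc2c1
F7 | step 3 | 1,12-dibromododecane (bought) | BrCCCCCCCCCCCCBr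
F8 | step 3 | dodecane-1,12-diylbis(triphenylphosphonium) dibromide | [Br-].[Br-].c1ccccc1[P+](c1ccccc1)(c1ccccc1)CCCCCCCCCCCC[P+](c1ccccc1)(c1ccccc1)c1ccccc1
F9 | step 3 | C12 bis-ylide (made in the flask) | c1ccccc1P(c1ccccc1)(c1ccccc1)=CCCCCCCCCCCC=P(c1ccccc1)(c1ccccc1)c1ccccc1
F10 | step 3 | macrocyclic 1,13-diene (E/Z mixture) | COc1cccc2C=CCCCCCCCCCCC=Cc3cccc(c3)Oc12
F11 | step 4 | macrocyclic triene (E/Z mixture) | COc1cccc2C=CCCCCC=CCCCCC=Cc3cccc(c3)Oc12
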